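**Retrosynthetic overview**
- Licoriphenone ⇐ its bis(allyl) ether on the resorcinol ring; Pd(0) deallylation is the only deprotection.
- Key bond C(=O)–CH2: an acyl anion (Breslow intermediate from 2,4-bis(allyloxy)benzaldehyde under thiazolium-carbene catalysis) adds to the ortho-quinone methide of the phloroglucinol ring; the carbonyl carbon and the benzylic carbon are both natively electrophilic.
- The ortho-quinone methide ⇐ phenolic Mannich base (N-methylation, then base) ⇐ 3,5-dimethoxy-4-prenylphenol + CH2O + Me2NH.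
- 3,5-Dimethoxy-4-prenylphenol ⇐ 3,5-dimethoxyphenol via its TIPS ether, lithiation between the two OMe groups and prenyl bromide.
- No ring is constructed: both benzene rings are bought.

Assumption: the target has no stereocentre and no stereogenic double bond (the prenyl alkene carries two identical methyls), so there is no stereochemistry to set.

**Step 1**
Reactants: 1 3,5-dimethoxyphenol
Product: 2 (3,5-dimethoxyphenoxy)tri(propan-2-yl)silane
Conditions: TIPSCl (1.1 eq), imidazole (2.2 eq), DMF, rt, 3 h
Reagents that add atoms: chlorotri(propan-2-yl)silane (TIPSCl), CC(C)[Si](Cl)(C(C)C)C(C)C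
Why: Imidazole-mediated O-silylation of a phenol; the bulky TIPS ether removes the acidic OH and is a poor, hindered director, so the next lithiation goes to the position between the two OMe groups.

**Step 2**
Reactants: 2 (3,5-dimethoxyphenoxy)tri(propan-2-yl)silane, 3 1-bromo-3-methylbut-2-ene (prenyl bromide)
Product: 6 3,5-dimethoxy-4-(3-methylbut-2-enyl)phenol, via aryllithium 4 (not isolated), via prenylated silyl ether 5 (not isolated)
Conditions: n-BuLi (1.1 eq), TMEDA (1.1 eq), THF, 0 °C → rt, 2 h; 3 (1.0 eq, kept limiting), −78 °C → rt; then TBAF (1.3 eq, 1 M in THF), rt, 30 min; aq. work-up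
Reagents that add atoms: none
Why: Directed ortho-metalation removes the C–H flanked and chelated by two OMe groups, the aryllithium is alkylated SN2 by the primary allylic bromide, and fluoride cleaves the aryl silyl ether in the same flask; no stereocentre is formed.

**Step 3**
Reactants: 6 3,5-dimethoxy-4-(3-methylbut-2-enyl)phenol, 7 formaldehyde
Product: 8 2-[(dimethylamino)methyl]-3,5-dimethoxy-4-(3-methylbut-2-enyl)phenol
Conditions: 37% aq. CH2O (1.0 eq), 40% aq. Me2NH (1.1 eq), EtOH, 0 °C → rt, 12 h
Reagents that add atoms: dimethylamine, CNC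
Why: Phenolic Mannich reaction; the iminium attacks ortho to the OH, and the only two free ring positions are equivalent by symmetry, so one equivalent of reagents gives a single mono-aminomethyl phenol.

**Step 4**
Reactants: 9 2,4-dihydroxybenzaldehyde
Product: 10 2,4-bis(prop-2-enyloxy)benzaldehyde
Conditions: allyl bromide (2.5 eq), K2CO3 (3 eq), DMF, 60 °C, 6 h
Reagents that add atoms: allyl bromide (3-bromoprop-1-ene), C=CCBr
Why: Williamson etherification gives base-stable phenol protection that is later removed under neutral Pd(0) conditions, sparing the prenyl group and avoiding acid-induced cyclodehydration to a 2-arylbenzofuran.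

**Step 5 (key step)**
Reactants: 8 2-[(dimethylamino)methyl]-3,5-dimethoxy-4-(3-methylbut-2-enyl)phenol, 10 2,4-bis(prop-2-enyloxy)benzaldehyde
Product: 13 1-[2,4-bis(prop-2-enyloxy)phenyl]-2-[6-hydroxy-2,4-dimethoxy-3-(3-methylbut-2-enyl)phenyl]ethan-1-one, via trimethylammonium iodide 11 (not isolated), via o-quinone methide 12 (not isolated)
Conditions: MeI (1.1 eq), MeCN, rt, 2 h, evaporate; then crude 11 in MeCN added over 4 h to 10 (1.5 eq), 3-benzyl-5-(2-hydroxyethyl)-4-methylthiazolium chloride (20 mol%), Cs2CO3 (2.0 eq), 4 Å MS, THF–MeCN, rt, Ar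
Reagents that add atoms: none
Why: Proposed new method: N-methylation turns NMe2 into an NMe3+ leaving group, carbonate deprotonates the phenol and 1,4-elimination releases the o-quinone methide 12 at low concentration, while the thiazol-2-ylidene converts aldehyde 10 into its Breslow intermediate (an acyl anion equivalent) that adds to the exocyclic CH2 of 12 with rearomatisation and then expels the carbene to give ketone 13; the closest known reaction type is the thiazolium-carbene-catalysed nucleophilic acylation (Stetter-type hydroacylation) of o-quinone methides generated in situ from o-silyloxybenzyl halides with fluoride, combined here with the known base-triggered release of o-quinone methides from phenolic Mannich-base methiodides.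

**Step 6**
Reactants: 13 1-[2,4-bis(prop-2-enyloxy)phenyl]-2-[6-hydroxy-2,4-dimethoxy-3-(3-methylbut-2-enyl)phenyl]ethan-1-one
Product: 14 licoriphenone, 1-(2,4-dihydroxyphenyl)-2-[6-hydroxy-2,4-dimethoxy-3-(3-methylbut-2-enyl)phenyl]ethan-1-one
Conditions: Pd(PPh3)4 (5 mol%), morpholine (6 eq), THF, rt, 2 h, Ar
Reagents that add atoms: none
Why: Tsuji–Trost-type deallylation; Pd(0) ionises both aryl allyl ethers to π-allyl complexes that morpholine traps, while the C-prenyl group, the ketone and the methyl ethers are inert and no stereocentre is involved.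

**Compound list**
1 | 3,5-dimethoxyphenol | COc1cc(O)cc(OC)c1 | starting material
2 | (3,5-dimethoxyphenoxy)tri(propan-2-yl)silane | COc1cc(O[Si](C(C)C)(C(C)C)C(C)C)cc(OC)c1 | intermediate
3 | 1-bromo-3-methylbut-2-ene (prenyl bromide) | CC(C)=CCBr | starting material
4 | [2,6-dimethoxy-4-(triisopropylsilyloxy)phenyl]lithium | COc1cc(O[Si](C(C)C)(C(C)C)C(C)C)cc(OC)c1[Li] | intermediate
5 | [3,5-dimethoxy-4-(3-methylbut-2-enyl)phenoxy]tri(propan-2-yl)silane | COc1cc(O[Si](C(C)C)(C(C)C)C(C)C)cc(OC)c1CC=C(C)C | intermediate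
6 | 3,5-dimethoxy-4-(3-methylbut-2-enyl)phenol | COc1cc(O)cc(OC)c1CC=C(C)C | intermediate
7 | formaldehyde | C=O | starting material
8 | 2-[(dimethylamino)methyl]-3,5-dimethoxy-4-(3-methylbut-2-enyl)phenol | COc1cc(O)c(CN(C)C)c(OC)c1CC=C(C)C | intermediate
9 | 2,4-dihydroxybenzaldehyde | O=Cc1ccc(O)cc1O | starting material
10 | 2,4-bis(prop-2-enyloxy)benzaldehyde | C=CCOc1ccc(C=O)c(OCC=C)c1 | intermediate
11 | [6-hydroxy-2,4-dimethoxy-3-(3-methylbut-2-enyl)phenyl]methyl-trimethylazanium iodide | COc1cc(O)c(C[N+](C)(C)C)c(OC)c1CC=C(C)C.[I-] | intermediate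
12 | 3,5-dimethoxy-4-(3-methylbut-2-enyl)-6-methylidenecyclohexa-2,4-dien-1-one (o-quinone methide) | C=C1C(=O)C=C(OC)C(CC=C(C)C)=C1OC | intermediate
13 | 1-[2,4-bis(prop-2-enyloxy)phenyl]-2-[6-hydroxy-2,4-dimethoxy-3-(3-methylbut-2-enyl)phenyl]ethan-1-one | C=CCOc1ccc(C(=O)Cc2c(O)cc(OC)c(CC=C(C)C)c2OC)c(OCC=C)c1 | intermediate
14 | licoriphenone | COc1cc(O)c(CC(=O)c2ccc(O)cc2O)c(OC)c1CC=C(C)C | target

**Totals**
Total step count: 6. Longest linear sequence: 5 (steps 1, 2, 3, 5, 6; step 4 is the one-step side branch).

**Three steps most likely to fail**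

Step 5 is the riskiest. The electron-rich o-quinone methide 12 can be captured by phenoxides of 11 or 13 to give methylene-bridged diarylmethanes, and the electron-rich, ortho-alkoxy aldehyde 10 may form its Breslow intermediate slowly. The fallback replaces the carbene catalysis by a stoichiometric acyl-anion equivalent; it sets out from 10 and comes back at 13. Aldehyde 10 is condensed with propane-1,3-dithiol (BF3·OEt2, CH2Cl2, 0 °C) to 2-[2,4-bis(prop-2-enyloxy)phenyl]-1,3-dithiane F1. n-BuLi (THF, −78 °C) gives {2-[2,4-bis(prop-2-enyloxy)phenyl]-1,3-dithian-2-yl}lithium F2 (2.1 eq). Crude 11 is added to it: the first equivalent deprotonates the phenol and releases 12, the second adds 1,4 to give 2-({2-[2,4-bis(prop-2-enyloxy)phenyl]-1,3-dithian-2-yl}methyl)-3,5-dimethoxy-4-(3-methylbut-2-enyl)phenol F3. MeI/CaCO3 in aqueous MeCN (40 °C) unmasks the ketone to give 13.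

Step 3 may give the bis-aminomethyl phenol or methylene-bridged dimers, because the ring is phloroglucinol-like. The fallback installs the carbon at the aldehyde oxidation level, which deactivates the ring after one substitution; it sets out from 6 and comes back at 8. Magnesium-mediated ortho-formylation (MgCl2, Et3N, paraformaldehyde, MeCN, reflux) gives 6-hydroxy-2,4-dimethoxy-3-(3-methylbut-2-enyl)benzaldehyde F4. Reductive amination (Me2NH, NaBH(OAc)3, 1,2-dichloroethane, rt) then gives 8.

Step 2 may suffer from incomplete or misdirected lithiation of 2, or from O-prenylation of the phenoxide during the one-pot desilylation. The fallback introduces the phenol oxygen last by C–H borylation; it sets out from 3 and comes back at 6. Commercial 1,3-dimethoxybenzene (COc1cccc(OC)c1) is lithiated (n-BuLi, THF, 0 °C → rt) to (2,6-dimethoxyphenyl)lithium F5, which is alkylated with 3 to 1,3-dimethoxy-2-(3-methylbut-2-enyl)benzene F6. Sterically controlled iridium-catalysed C–H borylation at the only position without an ortho substituent ([Ir(OMe)(cod)]2, dtbpy, B2pin2, THF, 60 °C) gives 2-[3,5-dimethoxy-4-(3-methylbut-2-enyl)phenyl]-4,4,5,5-tetramethyl-1,3,2-dioxaborolane F7. Oxidation with NaBO3·4H2O (THF/H2O, rt) gives 6.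

**Further compounds**
F1 | step 5 | 2-[2,4-bis(prop-2-enyloxy)phenyl]-1,3-dithiane | C=CCOc1ccc(C2SCCCS2)c(OCC=C)c1
F2 | step 5 | {2-[2,4-bis(prop-2-enyloxy)phenyl]-1,3-dithian-2-yl}lithium | C=CCOc1ccc(C2([Li])SCCCS2)c(OCC=C)c1
F3 | step 5 | 2-({2-[2,4-bis(prop-2-enyloxy)phenyl]-1,3-dithian-2-yl}methyl)-3,5-dimethoxy-4-(3-methylbut-2-enyl)phenol | C=CCOc1ccc(C2(Cc3c(O)cc(OC)c(CC=C(C)C)c3OC)SCCCS2)c(OCC=C)c1
F4 | step 3 | 6-hydroxy-2,4-dimethoxy-3-(3-methylbut-2-enyl)benzaldehyde | COc1cc(O)c(C=O)c(OC)c1CC=C(C)C
F5 | step 2 | (2,6-dimethoxyphenyl)lithium | COc1cccc(OC)c1[Li]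
F6 | step 2 | 1,3-dimethoxy-2-(3-methylbut-2-enyl)benzene | COc1cccc(OC)c1CC=C(C)C
F7 | step 2 | 2-[3,5-dimethoxy-4-(3-methylbut-2-enyl)phenyl]-4,4,5,5-tetramethyl-1,3,2-dioxaborolane | COc1cc(B2OC(C)(C)C(C)(C)O2)cc(OC)c1CC=C(C)C
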